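- I began in a one-step world, where each substrate took one partner, so half of the substrate charged cost 0.0330 M of partner.

substrate 0.066 M; time 1.0 h

1. the concentration of partner at which the part of the substrate that has reacted at 1.0 h is just 50%, in M

    substrate + partner → mono adduct + by-product (k1 = 0.36 /M/s)
    substrate + partner → other mono adduct + by-product (k2 = 0.43 /M/s)
    partner + mono adduct → bis adduct + by-product (k3 = 0.55 /M/s)
    partner + other mono adduct → bis adduct + by-product (k4 = 0.018 /M/s)
    partner + by-product ⇌ idle adduct, settled at all times (K5 = 1400 /M)
    partner ⇌ dormant form (K6 = 1.5, k6 = 0.014 /s)

- I then asked what the end state had to be, and carried one quantity: the exposure, meaning free partner concentration summed over time. Substrate falls exponentially in exposure at the summed constant of its two steps, whatever the free partner's curve, so the asked point lay at an exposure of 0.877 M·s.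
- Next I let the mono adduct take a second partner. At that exposure 0.0150 M of mono adduct had been made and 0.0116 M survived, so partner used rose to 0.0364 M. I dropped the other mono adduct's second step, its 0.018 /M/s being far smaller than the 0.55 /M/s of the mono adduct.
- Then I asked how fast that point was approached. Taking free by-product as equal to the partner used, I put free partner at about the spare partner, the charge less the partner used, divided by 53.5; this counts the dormant form as balanced, since its relaxation of 0.495 min is shorter than the hour.
- Spare partner therefore decayed near the end with a time of 27.5 min. As a rough allowance for the early spending, I added one such time to the hour. Starting from a spare equal to the partner used, this estimate gave 0.00151 M spare at the end, and I committed to 0.0379 M.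
- The forecast gave 0.0375 M, reasoning that “The idle-adduct trap and the fast dormant equilibrium then starve the reaction near the end”.
- The simulation gave 0.0375 M, lower than my figure. That charge is 0.568 of the substrate charged, with partner the limiting reagent, and substrate used had reached 47.6% at 0.500 h. As a reading, that stands for an exposure of 0.817 M·s, so the remaining time had to supply 0.0604 M·s. This means a mean free partner of 0.0895% of the charge, below the 0.164% still free at 0.500 h and above the 0.0450% free at 1.00 h.

All constants were drawn at random within sensible limits; the result is computed.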